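(The earlier runs and the new flask are simulated for substances that don't exist; scatter was added.)

Amounts first: percentages here count the starting material that a species holds, so one target counts as two, and each protic impurity that takes one starting material removes it from the charge before it can couple.

| flask | starting material | protic impurity | remark | time |
|---|---|---|---|---|
| Sunday's | 0.010 M | 0.15 mM | run made earlier |  |
| Thursday's | 0.010 M | 2.8 mM | run made earlier |  |
| maple | 0.010 M | 0.120 mM |  | 25 min |
| larch | 0.010 M | 0.250 mM |  | 25 min |
| ash | 0.010 M | 0.500 mM |  | 25 min |
| birch | 0.010 M | 1.00 mM |  | 25 min |
| elm | 0.010 M | 2.00 mM |  | 25 min |

| run | time / min | target / % |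
|---|---|---|
| Sunday's | 4.00 | 28 |
| Sunday's | 8.00 | 45 |
| Sunday's | 10.0 | 49 |
| Sunday's | 15.0 | 63 |
| Sunday's | 20.0 | 65 |
| Sunday's | 25.0 | 71 |
| Thursday's | 2.00 | 15 |
| Thursday's | 3.00 | 18 |
| Thursday's | 5.00 | 25 |
| Thursday's | 8.00 | 30 |
| Thursday's | 10.0 | 32 |
| Thursday's | 15.0 | 43 |
| Thursday's | 25.0 | 47 |

(standard deviation of a reading: 2 percentage points)

- percentages count the starting material that a species holds: one target or crystals counts as two
- target is meant together with its crystals
- solid, in amounts per volume of the solution: crystals
- steps thought possible: 2 starting material -> target; starting material + protic impurity -> quenched substrate; crystals <-> target
- the concentration of target that is asked is that of its free form alone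
- "hardly changes" means that all values lie within two and a half points (for a concentration: within two and a half percent of the largest)

- [target] (only what is free in solution) at the end for maple, larch, ash, birch, elm, in this order
- how that number moves from the first to the last of them (rises all the way / hardly changes / falls, then rises / rises, then falls / falls all the way)

We look for one number, and we reach it in two ways. The first compares the two end readings, Sunday's and Thursday's, and divides the target lost by the extra impurity, both taken as fractions of the charge:

toll = (71% − 47%) / ((2.8 mM − 0.15 mM) / 0.010 M) = 0.906

This is our toll, the share of charge lost as target for each share of charge taken by impurity.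

The second way uses Sunday's curve and the count of one impurity per starting material. Coupling of two starting material is second-order, so the reciprocal of the fraction left should grow evenly in time. Sunday's readings give a growth of 0.0961 min⁻¹ up to 10.0 min and 0.0979 min⁻¹ up to 25.0 min. Suppose, as our own assumption, that impurity takes a small slice of the charge early. The reciprocal then starts higher and grows as before, so the fraction left ends lower by the slice times the square of that fraction. The rest of the slice is target lost. With 29.0% left by Sunday's last target reading:

toll = one minus the square of the fraction left = 0.916

These two numbers share Sunday's last reading, but the first rests on Thursday's loss and the second on the one-for-one count, and they agree, so we trust the toll. Starting from Sunday's reading, it gives us: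

maple: 71.3%; elm: 54.2%

These are target and crystals together, which is what the readings count. The readings do not tell us how much of that sum is free, so we commit to the sum.

The forecast gives 0.00352 M for maple and 0.0027 M for elm, so its row falls all the way, and it calls these values “upper limits, correct only if nothing crystallises”.

The flasks gave 0.00127 M of free target in maple and 0.00126 M in elm: hardly changes.

    2 starting material → target (k = 5.40 M⁻¹ min⁻¹)
    starting material + protic impurity → quenched substrate (k = 77.0 M⁻¹ min⁻¹)
    crystals ⇌ target, rate k3*(cs3 - [target]) while solid is left; crystals form when [target] > cs3 (solubility = 1.20 mM, k = 0.610 min⁻¹)

In maple, counting each step's turnover up to 25 min, the quench passed its midpoint by 0.949 min, coupling by 5.32 min and the passage into crystals by 10.3 min. At 25 min the protic impurity, limiting reagent of the quench, stood at 0.0095% of its charge, and crystals held 46.5% of the 71.9% counted as target. From maple to elm the toll gives a drop of 17 percentage points, and target with its crystals stood at 55.4% in elm, with 30.3% in crystals. From larch to birch the toll gives 6.8 points, and target with its crystals stood at 70.7% in larch and 64.1% in birch.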